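Readings and results are calculated with made-up constants; noise was put on by code.

The ochre run is the flask asked about, so I read its rates, with the green run, charged with more initiator, beside it.

| flask | free monomer | protic impurity | initiator | remark | time |
|---|---|---|---|---|---|
| ochre | 1.5 M | 1.5 M | 7.5 mM | the very flask that is asked about, followed so far |  |
| green | 1.5 M | 1.5 M | 11 mM | run made earlier |  |
| flask | 1.5 M | 1.50 M | 7.5 mM |  | 3.0 h |

| run | time / min | monomer in chains / % | free monomer / % |
|---|---|---|---|
| ochre | 1.50 | 6.8 | 79.7 |
| ochre | 6.00 | 25.8 | 41.1 |
| ochre | 20.0 | 4.2 | 35.7 |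
| ochre | 80.0 | 0 | 11.8 |
| green | 1.50 | 10.2 | 76.9 |
| green | 6.00 | 29.4 | 38.7 |
| green | 20.0 | 3.6 | 36.5 |
| green | 80.0 | 0.5 | 11.9 |

(readings scatter by 0.3 percentage points)



- time up to 3.0 h at which monomer in chains stands highest
- the amount of monomer in chains, in percent of the free monomer charged, at that time
- the first time at which monomer in chains reaches 13 %, in the same percent, in min

Ochre loses free monomer at 0.135 min⁻¹ of its charge up to 1.50 min and at 0.0858 min⁻¹ up to 6.00 min, a slowing by a factor of 1.57. Then the loss drops to 0.00386 min⁻¹ up to 20.0 min, slower by a further factor of 22.2, while chains swing from gaining 0.0422 min⁻¹ to losing 0.0154 min⁻¹. Green brakes in the same window, to 0.00157 min⁻¹.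

So I carry one quantity: the stall level, the free-monomer share at which chains stop gaining and start giving back (the equilibrium monomer concentration). I take ochre at 6.00 min as still climbing and green as just over, so the mean of their readings gives 39.9 %. Reckoning at its last rates, I put ochre there at 6.14 min, with chains at about 26.4 %. At 80.0 min ochre reads 11.8 % free monomer and green 11.9 %.

The forecast puts the peak at 0.125 h and 31 % high; it puts the asked amount at 3 min, on the ground that “Ochre climbs almost linearly”. My height stands lower.

The flask peaks at 0.109 h with 26.0 %, and it reaches the asked amount at 2.30 min, earlier than the forecast.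

    free monomer + living end → monomer in chains + living end, rate k1*[living end]*[free monomer] (k = 59.0 L mol⁻¹ min⁻¹)
    free monomer + initiator → living end + monomer in chains (k = 0.250 L mol⁻¹ min⁻¹)
    monomer in chains + living end → free monomer + living end, rate k3*[living end] as long as [monomer in chains] is above zero (k = 35.0 min⁻¹)
    protic impurity + free monomer → quenched substrate (k = 0.0690 L mol⁻¹ min⁻¹)

At that peak this flask holds 39.5 % free monomer and 34.5 % quenched substrate. Its chains plus the stall level make 65.9 % of the monomer charge, beside 65.5 % protic impurity left of its own charge, which equals the monomer charge at 1.5 M. The neighbour with 0.030 M of initiator peaks at 39.1 %, so with the stall level I reckon about 21.0 % quenched substrate at its peak, less than the value in this flask. At 3.00 h that neighbour holds 5.27 % free monomer.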